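## The problem

Hyphenrone F is a single cyclooctane ring, numbered here as in the parent acylphloroglucinols: C1 (CH bearing the isobutyryl group), C2 (C=O), C3 (C(OH) bearing prenyl), C4 (C=O), C5 (CH–prenyl), C6 (CH2), C7 (CH–prenyl), C8 (quaternary; methyl and homoprenyl). An eight-membered carbocycle with five stereocenters is the central difficulty. End-to-end closure is disfavoured entropically and by transannular strain, and the four trisubstituted alkenes rule out metathesis, hydrogenation, ozonolysis and peracids. C5, C7 and C8 form a contiguous array (C8 quaternary, between C7 and C1) and can control one another reliably only while held in a six-membered ring. C3 stands alone between two carbonyl groups with only C5 as a near neighbour, and C1 lies between two ketones and is labile. The tertiary α-hydroxy-β-diketone at C2–C3–C4 is open to retro-Claisen cleavage and acyloin shifts under base, and an enolized 1,3-dione carrying a prenyl group cyclizes onto its alkene under strong acid, so this array must appear last. The enabling feature is the C2/C4 1,3-dione inside the ring: C4(=O), C5, C6, C7, C8 and C1 are the six atoms of a cyclohexanone, and C2–C3 is a two-carbon acyl unit inserted into its C1–C4 bond. That pattern is what the retro-aldol opening of a 3-oxycyclobutanone delivers, so the medium ring can be grown from a six-membered ring instead of being closed.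

## Retrosynthesis

**Target 21 to triketone 20.** The C3–O bond is cut first. The hydroxyl is the most fragile function and C3 is the only stereocenter without a ring-based control element, so it is introduced last by oxidation of the C3 enolate of 20. The forward step must select C3 over C1 and the face anti to the C5 prenyl group.

**Triketone 20 to dione 18 and Weinreb amide 19.** The C1–acyl bond is cut. C1 cannot carry the acyl group earlier, because it must be the free, nucleophilic enol ether carbon in the key step. The forward reaction is γ-acylation of the dianion of a 1,3-dione, and it must choose the C1 methylene over the C5 methine.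

**Dione 18 to silyl enol ether 11 and acid chloride 14 (key disconnection).** The bonds C1–C2 and C3–C4 are cut and C1–C4 is re-formed. The eight-membered dione with three secured stereocenters becomes a cyclohexanone enol ether plus a racemic five-carbon-chain acid chloride that already carries the C3 prenyl group. The neighbouring cut (inserting C3–C4 between C2 and C5) would make C5 the ring-fusion carbon and erase its configuration. The forward reaction needs a ketene that prefers the enol ether to three trisubstituted alkenes, and a fragmentation that opens the ring-fusion bond.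

**Enol ether 11 to enone 8 and bromide 9.** The C8–homoprenyl bond is cut. Conjugate addition to a 3-methyl-4-substituted cyclohexenone sets the quaternary C8 anti to the C7 prenyl group and delivers the enolate regiospecifically on the C1 side, where deprotonation could not place it.

**Enone 8 to enone 6 and prenyl bromide 7.** The C5–prenyl bond is cut. Kinetic alkylation on the six-membered ring sets the 1,3-trans relation C5/C7, which an eight-membered ring could not be trusted to give.

**Enone 6 to enone 4, and 4 to aldehyde 1 and enone 2.** The C8–CH3 bond is cut (conjugate methylation and re-oxidation), then C6–C7 and C1=C8 (Michael addition and aldol condensation). The only stereocenter not derived from another, C7, comes from an amine-catalysed Michael addition.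

**Acid chloride 14 to chloro acid 13 to acid 12.** The C–Cl bond is cut. The chlorine makes the ketene reactive enough for a [2+2] and is removed in the ring-expansion step.

## Roads not taken

**Alternative 1:** The most obvious plan is the biogenetic one. C1 and C5 are reconnected through a C9 carbonyl to give hyperforin A1, whose C5, C7 and C8 configuration is that of the target. Hydroxylation at C3 from the C9 face would give trione A2, and hydroxide-induced retro-Claisen opening of C1–C9 followed by loss of CO2 from C5 would give the target. It has the merit of fixing C3 on a rigid bicycle. Against it, A1 needs the full bicyclo[3.3.1]nonane machinery (two bridgehead quaternary carbons, bridgehead acylation) only for the bridge to be excised. The opening must also discriminate C9 from the equally non-enolizable C2 and C4 carbonyls of A2, and C5 is re-formed by an uncontrolled protonation. The chosen plan never builds the bridge and sets C5, C7 and C8 on a cyclohexenone in four steps.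

**Alternative 2:** Direct closure of an open chain, for example forming C3–C4 by an SmI2-mediated Reformatsky cyclization of bromo keto aldehyde A3 (or the corresponding Dieckmann or metathesis closures). The C5/C7/C8 triad with its quaternary center would have to be assembled acyclically, which costs many steps. The eight-membered closure is the step medium rings resist most, and metathesis is excluded by the four prenyl-type alkenes. The chosen plan makes the ring by fragmentation, which is driven by strain release and has no entropic penalty.

**Alternative 3:** A de Mayo reaction: photocycloaddition of the enol of 2-acylcyclohexanone A4 with an oxygenated alkene, then retro-aldol. This would insert C2–C3 with the acyl group already on C1 and only one possible fragmentation direction. Against it, the excited enol of A4 would be intercepted intramolecularly by the alkenyl chains on C5, C7 and C8. The inserted carbons would also arrive at the alcohol oxidation level and without the C3 prenyl group, so several redox and C–C steps would follow. The ground-state ketene variant chosen is polarity-controlled, brings C2 as a ketone and carries the C3 prenyl group.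

Key step: step 7

Remarks on the chemistry (assumptions):
- C1 lies between two carbonyl groups and is configurationally labile; its (R) configuration in the target is taken to be the one preferred at equilibrium, so it is left to settle and is not set by a reagent.
- 5-Methylhex-4-enal 1 and 5-methylhex-4-enoic acid 12 are taken as catalogue compounds. Atom labels C1–C8 in the text always refer to the target numbering given above; locants in compound names are systematic.

## Steps

Step 1
Reactants: 1 5-methylhex-4-enal; 2 but-3-en-2-one
Product: 4 (R)-4-(3-methylbut-2-en-1-yl)cyclohex-2-en-1-one, via keto aldehyde 3 (not isolated)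
Conditions: (R)-2-[diphenyl(trimethylsilyloxy)methyl]pyrrolidine (5 mol %), ethyl 3,4-dihydroxybenzoate (20 mol %), neat, 4 °C; then LiOH, i-PrOH, 25 °C
Reagents that add atoms: none
Why: Enamine-mediated Michael addition of the aldehyde to the enone on the face away from the diphenyl(silyloxy)methyl group should set the future C7 as (R); intramolecular aldol condensation then closes the cyclohexenone (organocatalytic Robinson annulation).

Step 2
Reactants: 4 (R)-4-(3-methylbut-2-en-1-yl)cyclohex-2-en-1-one
Product: 6 (R)-3-methyl-4-(3-methylbut-2-en-1-yl)cyclohex-2-en-1-one, via trimethylsilyl enol ether 5 (not isolated)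
Conditions: Me2CuLi, Me3SiCl, THF, −78 °C; then Pd(OAc)2 (10 mol %), O2 (1 atm), DMSO, 25 °C
Reagents that add atoms: lithium dimethylcuprate, [Li+].C[Cu-]C
Why: Cuprate conjugate addition with silyl trapping followed by Saegusa–Ito oxidation installs the β-methyl group and restores the enone under neutral conditions, so the γ-stereocenter is not touched; the transient methyl-bearing stereocenter is destroyed again.

Step 3
Reactants: 6 (R)-3-methyl-4-(3-methylbut-2-en-1-yl)cyclohex-2-en-1-one; 7 1-bromo-3-methylbut-2-ene
Product: 8 (4S,6S)-3-methyl-4,6-bis(3-methylbut-2-en-1-yl)cyclohex-2-en-1-one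
Conditions: LiN(i-Pr)2, THF, −78 °C; 7, DMPU, −78 → −30 °C
Reagents that add atoms: none
Why: Kinetic α'-enolate alkylation; A(1,2) strain with the 3-methyl group holds the C4 prenyl group pseudoaxial, so the electrophile should enter C6 on the opposite face and give the 4,6-trans isomer (C5/C7 of the target). The descriptor at C4 changes from R to S only through a change in CIP priorities.

Step 4
Reactants: 8 (4S,6S)-3-methyl-4,6-bis(3-methylbut-2-en-1-yl)cyclohex-2-en-1-one; 9 5-bromo-2-methylpent-2-ene
Product: 11 trimethyl{[(3R,4S,6S)-3-methyl-4,6-bis(3-methylbut-2-en-1-yl)-3-(4-methylpent-3-en-1-yl)cyclohex-1-en-1-yl]oxy}silane, via homoprenylmagnesium bromide 10 (not isolated)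
Conditions: 9, Mg, THF, 25 °C; then CuBr·SMe2 (10 mol %), Me3SiCl, HMPA, THF, −78 → −40 °C; Et3N, pentane, non-aqueous work-up
Reagents that add atoms: chlorotrimethylsilane, C[Si](C)(C)Cl
Why: Copper-catalysed, silyl-chloride-accelerated conjugate addition of the Grignard reagent should occur anti to the adjacent pseudoaxial prenyl group and create the quaternary C8 with methyl cis to the C7 prenyl group. The enolate is trapped as the silyl enol ether on the side of the quaternary carbon (C1=C4), a regiochemistry that deprotonation would not give.

Step 5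
Reactants: 12 5-methylhex-4-enoic acid
Product: 13 2-chloro-5-methylhex-4-enoic acid (racemic)
Conditions: LiN(i-Pr)2 (2.2 equiv), THF, −78 → 0 °C; CCl4, −78 → 25 °C; aq. HCl
Reagents that add atoms: carbon tetrachloride, ClC(Cl)(Cl)Cl
Why: α-Chlorination of a carboxylic acid dianion by positive-halogen transfer from CCl4, a method used for unsaturated acids; the stereocenter is irrelevant because it becomes the ketene carbon.

Step 6
Reactants: 13 2-chloro-5-methylhex-4-enoic acid
Product: 14 2-chloro-5-methylhex-4-enoyl chloride
Conditions: (COCl)2, DMF (cat.), CH2Cl2, 0 → 25 °C; distil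
Reagents that add atoms: oxalyl chloride, O=C(Cl)C(=O)Cl
Why: Standard acid chloride formation through the chloroiminium species; the neutral conditions leave the trisubstituted alkene alone.

Step 7
Reactants: 11 trimethyl{[(3R,4S,6S)-3-methyl-4,6-bis(3-methylbut-2-en-1-yl)-3-(4-methylpent-3-en-1-yl)cyclohex-1-en-1-yl]oxy}silane; 14 2-chloro-5-methylhex-4-enoyl chloride
Product: 18 (4S,6S,7S)-7-methyl-2,4,6-tris(3-methylbut-2-en-1-yl)-7-(4-methylpent-3-en-1-yl)cyclooctane-1,3-dione, via chloro(prenyl)ketene 15 (not isolated), via chlorocyclobutanone cycloadduct 16 (not isolated), via dechlorinated siloxycyclobutanone 17 (not isolated)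
Conditions: 14 (2 equiv), Et3N (slow addition), hexane, 25 °C; filter, concentrate; then Zn, AcOH, i-PrOH–H2O, 0 → 25 °C
Reagents that add atoms: none
Why: Et3N dehydrochlorinates 14 to ketene 15, whose electrophilic carbonyl carbon is attacked by the nucleophilic C1 of the enol ether while the chlorinated carbon closes onto the siloxy-bearing C4, so the four-membered ring of 16 is closed by a thermal, polarity-controlled [2+2] cycloaddition (Staudinger-type ketene–enol ether cycloaddition) that places C2(=O) on C1 and C3 on C4. Zn in AcOH then removes the α-chlorine through a zinc enolate (17), the acidic medium cleaves the silyl ether, and the freed β-hydroxycyclobutanone undergoes retro-aldol cleavage of the ring-fusion bond C1–C4, driven by release of cyclobutane strain; the eight-membered ring is therefore formed by fragmentation of the bicyclo[4.2.0]octanone and not by an end-to-end closure. The closest known reaction type is the two-carbon ring expansion of cycloalkanone silyl enol ethers to cycloalkane-1,3-diones through haloketene cycloadducts and reductive ring opening. The three stereocenters created in 16 (C1, C3, C4) are transient, since C4 becomes a carbonyl, C1 a methylene and C3 an enolizable dione methine, so no facial selectivity is asked of the cycloaddition and 18 is expected as a mixture of C3 epimers and enol forms. C5, C7 and C8 are carried through unchanged, C5 meeting only weak acid at or below room temperature. The step needs chemoselectivity of the ketene for the enol ether over three trisubstituted alkenes, which the far higher nucleophilicity of the silyl enol ether should secure, and it needs cleavage of C1–C4 instead of C3–C4, which is favoured when the chlorine is removed before the alkoxide is set free, because no halogen then stabilizes charge at C3 and C1–C4 is the more substituted, more strained ring-fusion bond.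

Step 8
Reactants: 18 (4S,6S,7S)-7-methyl-2,4,6-tris(3-methylbut-2-en-1-yl)-7-(4-methylpent-3-en-1-yl)cyclooctane-1,3-dione; 19 N-methoxy-N,2-dimethylpropanamide
Product: 20 (5R,6S,8S)-5-methyl-2,6,8-tris(3-methylbut-2-en-1-yl)-5-(4-methylpent-3-en-1-yl)-4-(2-methylpropanoyl)cyclooctane-1,3-dione
Conditions: LiN(i-Pr)2 (2.3 equiv), THF, −78 → −30 °C; 19, −78 → −40 °C; aq. NH4Cl
Reagents that add atoms: none
Why: γ-Acylation of a 1,3-dione dianion: after deprotonation at C3, the second proton should be taken from the C1 methylene and not the C5 methine, because a fully substituted enolate terminus at C5 would suffer A(1,3) strain with the C3 prenyl group. The more basic terminal carbon then adds to the Weinreb amide, whose chelated adduct prevents over-addition; C1 and C3 of 20 are labile and are obtained as epimer/enol mixtures.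

Step 9
Reactants: 20 (5R,6S,8S)-5-methyl-2,6,8-tris(3-methylbut-2-en-1-yl)-5-(4-methylpent-3-en-1-yl)-4-(2-methylpropanoyl)cyclooctane-1,3-dione
Product: 21 (2R,4R,5R,6S,8S)-2-hydroxy-5-methyl-2,6,8-tris(3-methylbut-2-en-1-yl)-5-(4-methylpent-3-en-1-yl)-4-(2-methylpropanoyl)cyclooctane-1,3-dione (hyphenrone F)
Conditions: KN(SiMe3)2 (1.05 equiv), THF, −78 °C; 3-phenyl-2-(phenylsulfonyl)oxaziridine, −78 °C; AcOH, −78 °C
Reagents that add atoms: 3-phenyl-2-(phenylsulfonyl)oxaziridine, O=S(=O)(c1ccccc1)N1OC1c1ccccc1
Why: Enolate hydroxylation with an N-sulfonyloxaziridine, which leaves the four alkenes untouched; of the two equilibrating monoenolates the one at C1 is shielded by the quaternary C8 and its own isobutyryl group, so oxygen should be accepted at C3. The oxidant should approach the planar C2–C3–C4 enolate on the face opposite the prenyl group of the neighbouring C5, which A(1,3) strain turns out of the enolate plane, placing OH trans to that group as in the target. The product alkoxide is buffered by the acidic C1–H, and C1 then settles in its assumed equilibrium configuration.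

## Compound list

1 | 5-methylhex-4-enal | CC(C)=CCCC=O | starting material
2 | but-3-en-2-one | CC(=O)C=C | starting material
3 | (R)-2-(3-methylbut-2-en-1-yl)-5-oxohexanal | O=C[C@@H](CC=C(C)C)CCC(C)=O | intermediate
4 | (R)-4-(3-methylbut-2-en-1-yl)cyclohex-2-en-1-one | O=C1C=C[C@@H](CC=C(C)C)CC1 | intermediate
5 | trimethyl{[(3R,4R)-3-methyl-4-(3-methylbut-2-en-1-yl)cyclohex-1-en-1-yl]oxy}silane | C[Si](C)(C)OC1=C[C@H](C)[C@@H](CC=C(C)C)CC1 | intermediate
6 | (R)-3-methyl-4-(3-methylbut-2-en-1-yl)cyclohex-2-en-1-one | O=C1C=C(C)[C@@H](CC=C(C)C)CC1 | intermediate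
7 | 1-bromo-3-methylbut-2-ene | CC(C)=CCBr | starting material
8 | (4S,6S)-3-methyl-4,6-bis(3-methylbut-2-en-1-yl)cyclohex-2-en-1-one | O=C1C=C(C)[C@@H](CC=C(C)C)C[C@@H]1CC=C(C)C | intermediate
9 | 5-bromo-2-methylpent-2-ene | CC(C)=CCCBr | starting material
10 | (4-methylpent-3-en-1-yl)magnesium bromide | CC(C)=CCC[Mg]Br | intermediate
11 | trimethyl{[(3R,4S,6S)-3-methyl-4,6-bis(3-methylbut-2-en-1-yl)-3-(4-methylpent-3-en-1-yl)cyclohex-1-en-1-yl]oxy}silane | CC(C)=CCC[C@]1(C)[C@@H](CC=C(C)C)C[C@H](CC=C(C)C)C(O[Si](C)(C)C)=C1 | intermediate
12 | 5-methylhex-4-enoic acid | CC(C)=CCCC(=O)O | starting material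
13 | 2-chloro-5-methylhex-4-enoic acid (racemic) | CC(C)=CCC(Cl)C(=O)O | intermediate
14 | 2-chloro-5-methylhex-4-enoyl chloride (racemic) | CC(C)=CCC(Cl)C(Cl)=O | intermediate
15 | 2-chloro-5-methylhexa-1,4-dien-1-one (chloro(prenyl)ketene) | CC(C)=CCC(Cl)=C=O | intermediate
16 | (2S,4S,5R)-8-chloro-5-methyl-2,4,8-tris(3-methylbut-2-en-1-yl)-5-(4-methylpent-3-en-1-yl)-1-[(trimethylsilyl)oxy]bicyclo[4.2.0]octan-7-one, cis-fused, mixture at C1, C6 and C8 | CC(C)=CCC[C@]1(C)[C@@H](CC=C(C)C)C[C@H](CC=C(C)C)C2(O[Si](C)(C)C)C1C(=O)C2(Cl)CC=C(C)C | intermediate
17 | (2S,4S,5R)-5-methyl-2,4,8-tris(3-methylbut-2-en-1-yl)-5-(4-methylpent-3-en-1-yl)-1-[(trimethylsilyl)oxy]bicyclo[4.2.0]octan-7-one, cis-fused, mixture at C1, C6 and C8 | CC(C)=CCC[C@]1(C)[C@@H](CC=C(C)C)C[C@H](CC=C(C)C)C2(O[Si](C)(C)C)C1C(=O)C2CC=C(C)C | intermediate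
18 | (4S,6S,7S)-7-methyl-2,4,6-tris(3-methylbut-2-en-1-yl)-7-(4-methylpent-3-en-1-yl)cyclooctane-1,3-dione, C2 labile | CC(C)=CCC[C@]1(C)[C@@H](CC=C(C)C)C[C@H](CC=C(C)C)C(=O)C(CC=C(C)C)C(=O)C1 | intermediate
19 | N-methoxy-N,2-dimethylpropanamide | CC(C)C(=O)N(C)OC | starting material
20 | (5R,6S,8S)-5-methyl-2,6,8-tris(3-methylbut-2-en-1-yl)-5-(4-methylpent-3-en-1-yl)-4-(2-methylpropanoyl)cyclooctane-1,3-dione, C2 and C4 labile | CC(C)=CCC[C@]1(C)[C@@H](CC=C(C)C)C[C@H](CC=C(C)C)C(=O)C(CC=C(C)C)C(=O)C1C(=O)C(C)C | intermediate
21 | (2R,4R,5R,6S,8S)-2-hydroxy-5-methyl-2,6,8-tris(3-methylbut-2-en-1-yl)-5-(4-methylpent-3-en-1-yl)-4-(2-methylpropanoyl)cyclooctane-1,3-dione (hyphenrone F) | CC(C)=CCC[C@]1(C)[C@@H](CC=C(C)C)C[C@H](CC=C(C)C)C(=O)[C@](O)(CC=C(C)C)C(=O)[C@H]1C(=O)C(C)C | target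

## Step count and least certain steps

Total step count: 9. Longest linear sequence: 7 (steps 1, 2, 3, 4, 7, 8, 9); steps 5 and 6 form a two-step branch to acid chloride 14.

**Step 7 (key step).** The enol ether carbon C1 sits next to the quaternary C8, so the cycloaddition may be slow. That would let the ketene dimerize, add to the side-chain alkenes, or end in ring-retaining C-acylation through silyl transfer in the dipolar intermediate. The cyclobutanol might also open toward C3 instead of C1, because C3 now carries a substituent. The fallback sets out from 11 and returns at 18. Dichloroketene (from Cl2CHCOCl and Et3N) is the smallest and most electrophilic ketene and is the partner for which this ring expansion is established. It should give the dichloro cycloadduct (2S,4S,5R)-8,8-dichloro-5-methyl-2,4-bis(3-methylbut-2-en-1-yl)-5-(4-methylpent-3-en-1-yl)-1-[(trimethylsilyl)oxy]bicyclo[4.2.0]octan-7-one F1. Zn/AcOH should take F1 to the C3-unsubstituted dione (4S,6S,7S)-7-methyl-4,6-bis(3-methylbut-2-en-1-yl)-7-(4-methylpent-3-en-1-yl)cyclooctane-1,3-dione F2, in which C3 is a methylene and ring-fusion cleavage is the course with direct precedent. C-Prenylation of F2 at the doubly activated C3 with 7 (K2CO3, acetone) then gives 18.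

**Step 8.** The second deprotonation may occur at the C5 methine instead of the neopentyl C1 methylene, leading to acylation at C5 or loss of C5 configuration on quench. Addition of the hindered C1 enolate to the amide may also be slow. The fallback sets out from 18 and returns at 20, replacing irreversible acylation by a reversible aldol addition followed by oxidation. The dianion of 18 is treated with 2-methylpropanal at −78 → −40 °C; an adduct at the congested C5 would revert, while the C1 adduct accumulates as the aldol (5R,6S,8S)-4-(1-hydroxy-2-methylpropyl)-5-methyl-2,6,8-tris(3-methylbut-2-en-1-yl)-5-(4-methylpent-3-en-1-yl)cyclooctane-1,3-dione F3. Dess–Martin oxidation of the secondary alcohol of F3 gives 20.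

**Step 9.** The oxidant may attack the wrong face of the C3 enolate, since the only control element is the C5 substituent of a flexible eight-membered ring. Oxidation at C1 and base-induced acyl shift in the product alkoxide are further risks. The fallback sets out from 11 and returns at 21. It introduces the two C3 substituents in the opposite order, so that the face the ring exposes is taken by the carbon electrophile and the oxygen ends on the other face. Compound 11 is taken through F1 to dione F2 as above. F2 is acylated at C1 as in step 8 to the triketone (5R,6S,8S)-5-methyl-6,8-bis(3-methylbut-2-en-1-yl)-5-(4-methylpent-3-en-1-yl)-4-(2-methylpropanoyl)cyclooctane-1,3-dione F4. F4 is benzoyloxylated at the unhindered C3 methylene (NaH, dibenzoyl peroxide, THF, 0 °C) to the benzoate (5R,6S,8S)-2-(benzoyloxy)-5-methyl-6,8-bis(3-methylbut-2-en-1-yl)-5-(4-methylpent-3-en-1-yl)-4-(2-methylpropanoyl)cyclooctane-1,3-dione F5. C-Prenylation of F5 with 7 (Cs2CO3, acetone) should give the prenylated benzoate (2R,5R,6S,8S)-2-(benzoyloxy)-5-methyl-2,6,8-tris(3-methylbut-2-en-1-yl)-5-(4-methylpent-3-en-1-yl)-4-(2-methylpropanoyl)cyclooctane-1,3-dione F6. Brief methanolysis of F6 (K2CO3, MeOH, 0 °C) releases 21. Whichever face the ring prefers, one of the two orders of introduction leads to the natural C3 configuration.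

## Further compounds

F1 | step 7 | (2S,4S,5R)-8,8-dichloro-5-methyl-2,4-bis(3-methylbut-2-en-1-yl)-5-(4-methylpent-3-en-1-yl)-1-[(trimethylsilyl)oxy]bicyclo[4.2.0]octan-7-one, cis-fused | CC(C)=CCC[C@]1(C)[C@@H](CC=C(C)C)C[C@H](CC=C(C)C)C2(O[Si](C)(C)C)C1C(=O)C2(Cl)Cl
F2 | step 7 | (4S,6S,7S)-7-methyl-4,6-bis(3-methylbut-2-en-1-yl)-7-(4-methylpent-3-en-1-yl)cyclooctane-1,3-dione | CC(C)=CCC[C@]1(C)[C@@H](CC=C(C)C)C[C@H](CC=C(C)C)C(=O)CC(=O)C1
F3 | step 8 | (5R,6S,8S)-4-(1-hydroxy-2-methylpropyl)-5-methyl-2,6,8-tris(3-methylbut-2-en-1-yl)-5-(4-methylpent-3-en-1-yl)cyclooctane-1,3-dione, mixture at C2, C4 and the carbinol carbon | CC(C)=CCC[C@]1(C)[C@@H](CC=C(C)C)C[C@H](CC=C(C)C)C(=O)C(CC=C(C)C)C(=O)C1C(O)C(C)C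
F4 | step 9 | (5R,6S,8S)-5-methyl-6,8-bis(3-methylbut-2-en-1-yl)-5-(4-methylpent-3-en-1-yl)-4-(2-methylpropanoyl)cyclooctane-1,3-dione, C4 labile | CC(C)=CCC[C@]1(C)[C@@H](CC=C(C)C)C[C@H](CC=C(C)C)C(=O)CC(=O)C1C(=O)C(C)C
F5 | step 9 | (5R,6S,8S)-2-(benzoyloxy)-5-methyl-6,8-bis(3-methylbut-2-en-1-yl)-5-(4-methylpent-3-en-1-yl)-4-(2-methylpropanoyl)cyclooctane-1,3-dione, C2 and C4 labile | CC(C)=CCC[C@]1(C)[C@@H](CC=C(C)C)C[C@H](CC=C(C)C)C(=O)C(OC(=O)c2ccccc2)C(=O)C1C(=O)C(C)C
F6 | step 9 | (2R,5R,6S,8S)-2-(benzoyloxy)-5-methyl-2,6,8-tris(3-methylbut-2-en-1-yl)-5-(4-methylpent-3-en-1-yl)-4-(2-methylpropanoyl)cyclooctane-1,3-dione, C4 labile | CC(C)=CCC[C@]1(C)[C@@H](CC=C(C)C)C[C@H](CC=C(C)C)C(=O)[C@](OC(=O)c2ccccc2)(CC=C(C)C)C(=O)C1C(=O)C(C)C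
A1 | alternative 1 | hyperforin (enol form), 4-hydroxy-8-methyl-3,5,7-tris(3-methylbut-2-en-1-yl)-8-(4-methylpent-3-en-1-yl)-1-(2-methylpropanoyl)bicyclo[3.3.1]non-3-ene-2,9-dione with the natural configuration | CC(C)C(=O)[C@]12C(=O)C(=C([C@](C1=O)(C[C@@H]([C@@]2(C)CCC=C(C)C)CC=C(C)C)CC=C(C)C)O)CC=C(C)C
A2 | alternative 1 | 3-hydroxy-8-methyl-3,5,7-tris(3-methylbut-2-en-1-yl)-8-(4-methylpent-3-en-1-yl)-1-(2-methylpropanoyl)bicyclo[3.3.1]nonane-2,4,9-trione, hydroxyl at C3 on the side of the C9 bridge | CC(C)C(=O)[C@]12C(=O)[C@@](O)(CC=C(C)C)C(=O)[C@](C1=O)(C[C@@H]([C@@]2(C)CCC=C(C)C)CC=C(C)C)CC=C(C)C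
A3 | alternative 2 | (2S,4S,5S)-8-bromo-5,11-dimethyl-2,4-bis(3-methylbut-2-en-1-yl)-5-(4-methylpent-3-en-1-yl)-7-oxododec-10-enal, mixture at C8 | CC(C)=CCC[C@@](C)(CC(=O)C(Br)CC=C(C)C)[C@@H](CC=C(C)C)C[C@H](CC=C(C)C)C=O
A4 | alternative 3 | (3R,4S,6S)-3-methyl-4,6-bis(3-methylbut-2-en-1-yl)-3-(4-methylpent-3-en-1-yl)-2-(2-methylpropanoyl)cyclohexan-1-one, C2 labile | CC(C)=CCC[C@]1(C)[C@@H](CC=C(C)C)C[C@H](CC=C(C)C)C(=O)C1C(=O)C(C)C
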